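(All runs are calculated with constants of no real substance; noise was put on by code.)

Count what is left.

| flask | substrate | reagent | free catalyst | added ligand | remark | time |
|---|---|---|---|---|---|---|
| alder | 0.27 M | 4 equiv | 0.5 mol% | 2.6 mM | run made earlier |  |
| oak | 0.33 M | 4 equiv | 0.5 mol% | 2.6 mM | run made earlier |  |
| maple | 0.37 M | 4 equiv | 0.5 mol% | 2.6 mM | run made earlier |  |
| larch | 0.25 M | 1.5 equiv | 0.5 mol% | 2.6 mM | run made earlier |  |
| amber | 0.25 M | 4.00 equiv | 0.15 mol% | 1.2 mM |  | 2.5 d |
| grey | 0.40 M | 1.00 equiv | 0.5 mol% | 2.6 mM |  | 2.5 d |
| ochre | 0.25 M | 4.00 equiv | 0.5 mol% | 2.6 mM |  | 2.5 d |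
| blue | 0.40 M | 1.00 equiv | 0.15 mol% | 2.6 mM |  | 2.5 d |
| teal | 0.25 M | 4.00 equiv | 0.15 mol% | 2.6 mM |  | 2.5 d |

- alder (time / h: target / %, substrate / %): 4.00: 8, 92; 10.0: 18, 84; 20.0: 28, 66; 30.0: 37, 55; 40.0: 48, 41
- oak (time / h: target / %, substrate / %): 3.00: 6, 93; 6.00: 14, 90; 12.0: 22, 76; 20.0: 33, 61; 40.0: 53, 35
- maple (time / h: target / %, substrate / %): 3.00: 7, 91; 6.00: 17, 85; 12.0: 22, 72; 20.0: 37, 58; 40.0: 57, 27
- larch (time / h: target / %, substrate / %): 8.00: 9, 93; 15.0: 11, 89; 25.0: 15, 79; 30.0: 19, 78; 40.0: 23, 71

(each reading ± 1.5 percentage points)

- all flasks from highest to lowest amount of target, in percent of the substrate charged, at 2.5 d (amber / grey / ochre / blue / teal)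
- the amount of target, in percent of the substrate charged of the flask you put first, at 2.5 d
- the amount of target, in percent of the substrate charged of the flask you put last, at 2.5 d

- no earlier run changes the charge of added ligand; that part of a forecast is a guess

Why follow the substrate and not the target? Target is one part of what the substrate becomes, 78.1% of the substrate gone at maple's last reading, whereas in the four earlier runs the fraction of substrate left, f, falls by about equal factors in equal times, so its logarithm simply adds up.

What do you read from it, then? With [B] the starting concentration of reagent and t the time, I turn the sign of the logarithm of f and divide by [B] and t; this κ, the apparent second-order constant, averages 0.0214 /M/h over the last readings of the four runs, and it reads 0.0221 /M/h in maple and 0.0228 /M/h in larch, although maple starts with 3.95 times larch's reagent.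

And ochre? Treating its reagent as constant at the charge, the pseudo-first-order view, I reckon 27.7% of the substrate left at 2.5 d, and with the share above 56.5% target.

Where is that weak? Alder, oak, maple and larch share a loading of 0.5 mol% and 2.6 mM of added ligand, so κ belongs to that pair, and for the flasks at 0.15 mol% it says nothing I would sign.

Grey has the pair, so does κ serve there? Not with a number I would sign, since at 1.00 equiv the reagent falls along with the substrate, and each earlier run was charged with more reagent than that.

The forecast gives ochre > amber > teal > grey > blue, with 57% for the first flask and 17% for the last. Its top stands a little above my 56.5%, and of amber it says: “if ligand suppresses free catalyst, as I guess, it beats teal”.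

The flasks stand ochre > grey > amber > teal > blue.

    target + free catalyst ⇌ isomer of the product + free catalyst, rate k1*[free catalyst]*[target] forward; the back reaction follows from the equilibrium constant (K = 0.670, k = 53.0 /M/h)
    substrate + catalyst intermediate A → catalyst intermediate B (k = 41.0 /M/h)
    catalyst intermediate C → free catalyst + target (k = 28.0 /h)
    free catalyst + added ligand ⇌ idle complex, settled at all times (K = 790 /M)
    reagent + free catalyst ⇌ catalyst intermediate A (K = 99.0 /M, k = 16.0 /M/h)
    catalyst intermediate B → by-product + catalyst intermediate C (k = 1300 /h)

Ochre holds 57.5% of target and blue 12.5%. Grey holds more target than amber, 31.6% against 28.5%, with 51.9% of its substrate left against 67.8% in amber. With κ at 0.0214 /M/h, ochre should keep 27.7% of its substrate and keeps 26.6%. The neighbour of ochre charged with 6.80 equiv of reagent should keep 11.3% by the same κ, and it keeps 17%.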